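Ring A is numbered C1 (C=O), C2=C3, C4 (OMe), C5, C6 (quaternary); C7/C8 are the side chain and C9–C11 the allyl group. The plan exploits the position of quaternary C6 between the ring A acyl carbon C1 and the allyl methylene C9: an acyl–palladium bond added across a C6=C9 methylene leaves palladium on C9 without any β-hydrogen. One double carbonylation thus forges C1–C2, C1–C6 and C9–C10, closes ring A as the enone and sets C6. Its precursor is an acyclic (Z)-alkenyl iodide carrying the C4 methyl ether, the C6=C9 methylene and the silylated C7/C8 syn-aldol unit. The CH2CO2Me arm later becomes the allyl group.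

Key step: step 9

Assumption: the enol borinate made with (+)-Ipc2BCl (from (−)-α-pinene) is taken to attack the Si face of a (Z)-enal, the sense established for methyl ketones, which corresponds to 4S.

Step 1
Reactants: 1 (S)-4-benzyl-3-propionyloxazolidin-2-one; 2 veratraldehyde (3,4-dimethoxybenzaldehyde)
Product: 4 (S)-4-benzyl-3-[(2S,3S)-3-(3,4-dimethoxyphenyl)-3-hydroxy-2-methylpropanoyl]oxazolidin-2-one, via dibutylboron enolate 3 (not isolated)
Conditions: Bu2BOTf, iPr2NEt, CH2Cl2, 0 °C; 2, −78 → 0 °C; then pH 7 buffer, MeOH, 30% H2O2, 0 °C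
Reagents that add atoms: none
Why: Evans syn aldol: the (Z)-boron enolate 3 adds through a Zimmerman–Traxler chair on the enolate face remote from the benzyl group, which should set C7 and C8 together as the (2S,3S) syn pair required by the target.

Step 2
Reactants: 4 Evans syn aldol adduct
Product: 5 (2S,3S)-3-(3,4-dimethoxyphenyl)-3-hydroxy-N-methoxy-N,2-dimethylpropanamide
Conditions: MeNH(OMe)·HCl, AlMe3, CH2Cl2, −10 °C → rt; aq. potassium sodium tartrate
Reagents that add atoms: N,O-dimethylhydroxylamine hydrochloride, CNOC.Cl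
Why: Weinreb aminolysis: the aluminium amide made from AlMe3 and the hydroxylamine salt attacks the exocyclic imide carbonyl, assisted by the free β-hydroxyl, and releases the auxiliary without touching C7 or C8.

Step 3
Reactants: 5 hydroxy Weinreb amide
Product: 6 (2S,3S)-3-(tert-butyldimethylsilyloxy)-3-(3,4-dimethoxyphenyl)-N-methoxy-N,2-dimethylpropanamide
Conditions: TBSOTf, 2,6-lutidine, CH2Cl2, 0 °C
Reagents that add atoms: tert-butyldimethylsilyl triflate, CC(C)(C)[Si](C)(C)OS(=O)(=O)C(F)(F)F
Why: Silylation of a secondary benzylic alcohol with a silyl triflate and a hindered pyridine base is routine, and the silyl ether masks the only internal nucleophile that could later intercept an acylpalladium or be oxidised in step 11.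

Step 4
Reactants: 6 silylated Weinreb amide
Product: 7 (3S,4S)-4-(tert-butyldimethylsilyloxy)-4-(3,4-dimethoxyphenyl)-3-methylbutan-2-one
Conditions: MeMgBr, THF, 0 °C
Reagents that add atoms: methylmagnesium bromide, C[Mg]Br
Why: Weinreb ketone synthesis: magnesium chelation by the N-methoxy amide holds the addition at the mono-adduct stage, so only the methyl ketone forms and the C7 centre is not enolised at 0 °C.

Step 5
Reactants: 8 ethyl (Z)-3-iodoacrylate
Product: 9 (Z)-3-iodoacrolein
Conditions: iBu2AlH (1.05 equiv), CH2Cl2, −78 °C; MeOH, aq. potassium sodium tartrate; kept cold and dark, used at once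
Reagents that add atoms: none
Why: Partial reduction of an ester with one equivalent of iBu2AlH at −78 °C stops at the aldehyde, and cold, dark and acid-free handling preserves the Z geometry of this isomerisation-prone enal.

Step 6
Reactants: 7 methyl ketone; 9 (Z)-3-iodoacrolein
Product: 11 (1S,2S,5S,6Z)-1-(tert-butyldimethylsilyloxy)-1-(3,4-dimethoxyphenyl)-5-hydroxy-7-iodo-2-methylhept-6-en-3-one, via diisopinocampheylboron enolate 10 (not isolated)
Conditions: (+)-Ipc2BCl, NEt3, Et2O, 0 °C; 9, −78 → −20 °C; then pH 7 buffer, MeOH, 30% H2O2, 0 °C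
Reagents that add atoms: none
Why: Paterson boron aldol of a methyl ketone: Ipc2BCl and NEt3 enolise only the methyl side to give 10, whose pinene-derived ligands should direct attack to the Si face of 9 and so set C4 as S, the minor C4 epimer being a diastereomer that chromatography can remove.

Step 7
Reactants: 11 β-hydroxy ketone
Product: 12 (1S,2S,5S,6Z)-1-(tert-butyldimethylsilyloxy)-1-(3,4-dimethoxyphenyl)-7-iodo-5-methoxy-2-methylhept-6-en-3-one
Conditions: Me3OBF4, 1,8-bis(dimethylamino)naphthalene, 4 Å MS, CH2Cl2, 0 °C → rt, dark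
Reagents that add atoms: trimethyloxonium tetrafluoroborate, C[O+](C)C.F[B-](F)(F)F
Why: O-Methylation with Meerwein salt and a non-nucleophilic proton scavenger works under essentially neutral conditions, so the aldol suffers neither retro-aldol cleavage nor β-elimination nor epimerisation at C7.

Step 8
Reactants: 12 β-methoxy ketone
Product: 13 tert-butyl{[(1S,2R,5S,6Z)-1-(3,4-dimethoxyphenyl)-7-iodo-5-methoxy-2-methyl-3-methylidenehept-6-en-1-yl]oxy}dimethylsilane
Conditions: Cp2TiMe2, toluene, 70 °C, dark
Reagents that add atoms: dimethyltitanocene Cp2TiMe2, [CH3-].[CH3-].[Ti+4].c1cc[cH-]c1.c1cc[cH-]c1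
Why: Petasis methylenation: the neutral titanium methylidene formed on heating converts the enolisable β-methoxy ketone into the C6=C9 methylene by a [2+2]/retro-[2+2] sequence without base, so C7, the methyl ether and the alkenyl iodide should survive.

Step 9
Reactants: 13 (Z)-alkenyl iodide with the C6=C9 methylene; 14 carbon monoxide (two molecules); 15 methanol
Product: 20 methyl 2-[(1R,5S)-1-{(1S,2R)-1-(tert-butyldimethylsilyloxy)-1-(3,4-dimethoxyphenyl)propan-2-yl}-5-methoxy-2-oxocyclohex-3-en-1-yl]acetate, via alkenylpalladium iodide 16 (not isolated), via alkenoylpalladium iodide 17 (not isolated), via neopentylpalladium iodide 18 (not isolated), via acylpalladium iodide 19 (not isolated)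
Conditions: PdCl2(PPh3)2 (5 mol %), CO (40 atm), NEt3 (2 equiv), MeOH (4 equiv), MeCN–benzene 1:1, 100 °C, autoclave
Reagents that add atoms: carbon monoxide, [C-]#[O+] (twice); methanol, CO
Why: Zerovalent palladium, formed from PdCl2(PPh3)2 under CO and NEt3, inserts into the carbon–iodine bond to give 16, CO insertion gives 17 (bond C1–C2), syn acylpalladation of C6=C9 gives 18 (bond C1–C6), and 18, which has no β-hydrogen, takes up a second CO to give 19 (bond C9–C10), which methanol cleaves to 20 while NEt3 binds the hydrogen iodide. The closest known reaction type is the carbonylative cyclisation of 1-iodo-1,5-dienes bearing a 1,1-disubstituted alkene, that is cyclic acylpalladation ended by alkoxycarbonylation. Ring A closes in the 6-exo-trig mode and the Z geometry of the iodide becomes the cis C2=C3 bond of the enone. C6 is the only new stereocentre: the four-centre insertion needs the Pd–C1 bond parallel to C6=C9, which places C9 axial and the C7 branch equatorial on the developing half-chair, so that a pseudo-equatorial C4 methoxyl, free of 1,3-diaxial contact with the CH2–Pd unit, ends up cis to the C7 branch as in the target, and the C7 rotamer with its hydrogen turned towards C5 keeps the bulky C8 branch on the face away from the incoming acyl group. The step needs CO uptake to outrun direct 5-exo carbopalladation, which the high CO pressure secures, and ring closure to outrun methanolysis of 17, which the Z alkene (acyl group held next to C6=C9) and the use of only a few equivalents of methanol in place of methanol as solvent secure. The silyl ether on O8 and the absence of any other alkene leave 17, 18 and 19 no competing partner.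

Step 10
Reactants: 20 ring A enone ester
Product: 21 (4S,6S)-6-{(1S,2R)-1-(tert-butyldimethylsilyloxy)-1-(3,4-dimethoxyphenyl)propan-2-yl}-6-(2-hydroxyethyl)-4-methoxycyclohex-2-en-1-ol (mixture of C1 epimers)
Conditions: iBu2AlH (5 equiv), CH2Cl2, −78 → 0 °C; aq. potassium sodium tartrate
Reagents that add atoms: none
Why: Exhaustive iBu2AlH reduction takes the ester to the primary alcohol and the enone to the allylic alcohol by 1,2-addition, and the uncontrolled C1 carbinol centre does not matter because it is reoxidised in step 11.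

Step 11
Reactants: 21 diol
Product: 22 2-[(1R,5S)-1-{(1S,2R)-1-(tert-butyldimethylsilyloxy)-1-(3,4-dimethoxyphenyl)propan-2-yl}-5-methoxy-2-oxocyclohex-3-en-1-yl]acetaldehyde
Conditions: (COCl)2, DMSO, CH2Cl2, −78 °C; NEt3, −78 → 0 °C
Reagents that add atoms: none
Why: Swern oxidation activates both hydroxyls before the base is added, so both are oxidised together and the hydroxy aldehyde stage, which with a stepwise oxidant could close to a lactol and be over-oxidised to a lactone, is avoided.

Step 12
Reactants: 22 keto aldehyde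
Product: 23 (4S,6S)-6-allyl-6-{(1S,2R)-1-(tert-butyldimethylsilyloxy)-1-(3,4-dimethoxyphenyl)propan-2-yl}-4-methoxycyclohex-2-en-1-one
Conditions: Ph3PCH3Br, KN(SiMe3)2, THF, 0 °C; 22, −78 → 0 °C
Reagents that add atoms: methyltriphenylphosphonium bromide, C[P+](c1ccccc1)(c1ccccc1)c1ccccc1.[Br-]
Why: Wittig methylenation with one equivalent of ylide at low temperature is selective for the unhindered aldehyde, because the enone carbonyl is conjugated and flanked by quaternary C6, and it completes the allyl group C9–C11.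

Step 13
Reactants: 23 silyl ether of the target
Product: 24 (4S,6S)-6-allyl-6-[(1S,2R)-1-(3,4-dimethoxyphenyl)-1-hydroxypropan-2-yl]-4-methoxycyclohex-2-en-1-one (CNP0138111.1)
Conditions: HF·pyridine, pyridine, THF, 0 °C → rt
Reagents that add atoms: none
Why: Fluoride-induced desilylation in a pyridine-buffered medium frees the C8 hydroxyl without ionising the electron-rich benzylic position and without the basic conditions that could epimerise C4.

Compound list
1 | (S)-4-benzyl-3-propionyloxazolidin-2-one | CCC(=O)N1[C@@H](Cc2ccccc2)COC1=O | starting material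
2 | 3,4-dimethoxybenzaldehyde | COc1ccc(C=O)cc1OC | starting material
3 | dibutylboron (Z)-enolate of 1 | C/C=C(\OB(CCCC)CCCC)N1[C@@H](Cc2ccccc2)COC1=O | intermediate
4 | (S)-4-benzyl-3-[(2S,3S)-3-(3,4-dimethoxyphenyl)-3-hydroxy-2-methylpropanoyl]oxazolidin-2-one | O=C([C@@H](C)[C@H](O)c1ccc(OC)c(OC)c1)N1[C@@H](Cc2ccccc2)COC1=O | intermediate
5 | (2S,3S)-3-(3,4-dimethoxyphenyl)-3-hydroxy-N-methoxy-N,2-dimethylpropanamide | CON(C)C(=O)[C@@H](C)[C@H](O)c1ccc(OC)c(OC)c1 | intermediate
6 | (2S,3S)-3-(tert-butyldimethylsilyloxy)-3-(3,4-dimethoxyphenyl)-N-methoxy-N,2-dimethylpropanamide | CON(C)C(=O)[C@@H](C)[C@H](O[Si](C)(C)C(C)(C)C)c1ccc(OC)c(OC)c1 | intermediate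
7 | (3S,4S)-4-(tert-butyldimethylsilyloxy)-4-(3,4-dimethoxyphenyl)-3-methylbutan-2-one | CC(=O)[C@@H](C)[C@H](O[Si](C)(C)C(C)(C)C)c1ccc(OC)c(OC)c1 | intermediate
8 | ethyl (Z)-3-iodoacrylate | CCOC(=O)/C=C\I | starting material
9 | (Z)-3-iodoacrolein | O=C/C=C\I | intermediate
10 | diisopinocampheylboron enolate of 7 (terminal CH2=C(OB) enolate, ligands from (−)-α-pinene) | C=C(OB([C@H]1C[C@H]2C[C@@H]([C@@H]1C)C2(C)C)[C@H]1C[C@H]2C[C@@H]([C@@H]1C)C2(C)C)[C@@H](C)[C@H](O[Si](C)(C)C(C)(C)C)c1ccc(OC)c(OC)c1 | intermediate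
11 | (1S,2S,5S,6Z)-1-(tert-butyldimethylsilyloxy)-1-(3,4-dimethoxyphenyl)-5-hydroxy-7-iodo-2-methylhept-6-en-3-one | I/C=C\[C@@H](O)CC(=O)[C@@H](C)[C@H](O[Si](C)(C)C(C)(C)C)c1ccc(OC)c(OC)c1 | intermediate
12 | (1S,2S,5S,6Z)-1-(tert-butyldimethylsilyloxy)-1-(3,4-dimethoxyphenyl)-7-iodo-5-methoxy-2-methylhept-6-en-3-one | I/C=C\[C@@H](OC)CC(=O)[C@@H](C)[C@H](O[Si](C)(C)C(C)(C)C)c1ccc(OC)c(OC)c1 | intermediate
13 | tert-butyl{[(1S,2R,5S,6Z)-1-(3,4-dimethoxyphenyl)-7-iodo-5-methoxy-2-methyl-3-methylidenehept-6-en-1-yl]oxy}dimethylsilane (key-step precursor) | I/C=C\[C@@H](OC)CC(=C)[C@@H](C)[C@H](O[Si](C)(C)C(C)(C)C)c1ccc(OC)c(OC)c1 | intermediate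
14 | carbon monoxide | [C-]#[O+] | starting material
15 | methanol | CO | starting material
16 | (Z)-alkenylpalladium iodide from 13 (PPh3 and CO ligands not drawn) | I[Pd]/C=C\[C@@H](OC)CC(=C)[C@@H](C)[C@H](O[Si](C)(C)C(C)(C)C)c1ccc(OC)c(OC)c1 | intermediate
17 | (Z)-alkenoylpalladium iodide, C1–C2 formed (ligands not drawn) | I[Pd]C(=O)/C=C\[C@@H](OC)CC(=C)[C@@H](C)[C@H](O[Si](C)(C)C(C)(C)C)c1ccc(OC)c(OC)c1 | intermediate
18 | neopentylpalladium iodide, ring A closed, palladium on C9 (ligands not drawn) | I[Pd]C[C@@]1([C@@H](C)[C@H](O[Si](C)(C)C(C)(C)C)c2ccc(OC)c(OC)c2)C[C@H](OC)C=CC1=O | intermediate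
19 | acylpalladium iodide, C9–C10 formed (ligands not drawn) | I[Pd]C(=O)C[C@@]1([C@@H](C)[C@H](O[Si](C)(C)C(C)(C)C)c2ccc(OC)c(OC)c2)C[C@H](OC)C=CC1=O | intermediate
20 | methyl 2-[(1R,5S)-1-{(1S,2R)-1-(tert-butyldimethylsilyloxy)-1-(3,4-dimethoxyphenyl)propan-2-yl}-5-methoxy-2-oxocyclohex-3-en-1-yl]acetate (key-step product) | COC(=O)C[C@@]1([C@@H](C)[C@H](O[Si](C)(C)C(C)(C)C)c2ccc(OC)c(OC)c2)C[C@H](OC)C=CC1=O | intermediate
21 | (4S,6S)-6-{(1S,2R)-1-(tert-butyldimethylsilyloxy)-1-(3,4-dimethoxyphenyl)propan-2-yl}-6-(2-hydroxyethyl)-4-methoxycyclohex-2-en-1-ol, C1 epimers | OCC[C@@]1([C@@H](C)[C@H](O[Si](C)(C)C(C)(C)C)c2ccc(OC)c(OC)c2)C[C@H](OC)C=CC1O | intermediate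
22 | 2-[(1R,5S)-1-{(1S,2R)-1-(tert-butyldimethylsilyloxy)-1-(3,4-dimethoxyphenyl)propan-2-yl}-5-methoxy-2-oxocyclohex-3-en-1-yl]acetaldehyde | O=CC[C@@]1([C@@H](C)[C@H](O[Si](C)(C)C(C)(C)C)c2ccc(OC)c(OC)c2)C[C@H](OC)C=CC1=O | intermediate
23 | (4S,6S)-6-allyl-6-{(1S,2R)-1-(tert-butyldimethylsilyloxy)-1-(3,4-dimethoxyphenyl)propan-2-yl}-4-methoxycyclohex-2-en-1-one | C=CC[C@@]1([C@@H](C)[C@H](O[Si](C)(C)C(C)(C)C)c2ccc(OC)c(OC)c2)C[C@H](OC)C=CC1=O | intermediate
24 | (4S,6S)-6-allyl-6-[(1S,2R)-1-(3,4-dimethoxyphenyl)-1-hydroxypropan-2-yl]-4-methoxycyclohex-2-en-1-one | C=CC[C@@]1([C@@H](C)[C@H](O)c2ccc(OC)c(OC)c2)C[C@H](OC)C=CC1=O | target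

Total step count: 13. Longest linear sequence: 12 (steps 1–4 and 6–13; step 5 is the side branch).

Steps most likely to fail

Step 9. What may go wrong: methanolysis of the alkenoylpalladium before ring closure, carbopalladation before CO uptake, or weak facial discrimination at C6 if the C7 centre works against the C4 centre.
- Fallback (sets out from 13, comes back at 23, replaces steps 9 to 12): the ring carbonyl carbon is taken from the C9 methylene instead of from CO, and the quaternary centre is made last on the closed ring.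
- Hydroboration of the 1,1-disubstituted alkene of 13 with 9-BBN, then oxidation with NaBO3, should give the primary alcohol F1. The iodoalkene is far less reactive towards 9-BBN.
- Dess–Martin oxidation gives the α-branched aldehyde F2.
- An intramolecular Nozaki–Hiyama–Kishi reaction (CrCl2, cat. NiCl2, DMF, high dilution) joins C2 to the aldehyde carbon and gives the cyclohexenol F3.
- A second Dess–Martin oxidation gives the 6-monosubstituted enone F4, whose C6 configuration is irrelevant.
- Kinetic deprotonation at C6 with LiN(iPr)2 at −78 °C followed by allyl bromide gives 23. The electrophile enters axially and therefore trans to the pseudo-equatorial C4 methoxyl.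

Step 6. What may go wrong: insufficient facial selectivity at C4, because the boron reagent has to override the bias of the neighbouring C7 methyl centre, and Z-to-E drift of the iodoenal before or during the addition.
- Fallback (sets out from 7, comes back at 13, replaces steps 5 to 8): C4 is set by a catalytic asymmetric glyoxylate-ene reaction and the iodoalkene is made last.
- Petasis methylenation of 7 gives the isopropenyl compound F5.
- Methyl glyoxylate, with the catalyst from (S)-BINOL and TiCl2(OiPr)2 (4 Å MS, CH2Cl2, −30 °C), bonds to the CH2 terminus and takes a hydrogen from the methyl group. This gives the (S)-α-hydroxy ester F6 with the C6=C9 methylene already in place.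
- Me3OBF4 and 1,8-bis(dimethylamino)naphthalene give the methyl ether F7.
- iBu2AlH at −78 °C gives the α-methoxy aldehyde F8.
- Stork–Zhao olefination with (iodomethyl)triphenylphosphonium iodide and NaN(SiMe3)2 in THF at −78 °C gives 13.

Step 8. What may go wrong: slow methylenation of the hindered ketone at the temperature the titanium reagent needs, with thermal loss of methanol or drift of the iodoalkene geometry.
- Fallback (sets out from 12, comes back at 13): a Peterson olefination in two stages.
- Me3SiCH2MgCl with CeCl3 in THF at −78 °C adds to the ketone and gives the tertiary β-hydroxysilane F9; either C6 epimer serves.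
- Mild acid (silica gel or a trace of camphorsulfonic acid in CH2Cl2) then induces the elimination to 13.
- Strong base is avoided because it would dehydroiodinate the (Z)-iodoalkene.

Further compounds
F1 | step 9 | primary alcohol, 13 with C6=C9 turned into CH–CH2OH (4S,7R,8S; C6 epimers) | I/C=C\[C@@H](OC)CC(CO)[C@@H](C)[C@H](O[Si](C)(C)C(C)(C)C)c1ccc(OC)c(OC)c1
F2 | step 9 | α-branched aldehyde, CH–CHO at C6 (4S,7R,8S; C6 epimers) | I/C=C\[C@@H](OC)CC(C=O)[C@@H](C)[C@H](O[Si](C)(C)C(C)(C)C)c1ccc(OC)c(OC)c1
F3 | step 9 | (4S)-6-{(1S,2R)-1-(tert-butyldimethylsilyloxy)-1-(3,4-dimethoxyphenyl)propan-2-yl}-4-methoxycyclohex-2-en-1-ol (C1 and C6 epimers) | C1([C@@H](C)[C@H](O[Si](C)(C)C(C)(C)C)c2ccc(OC)c(OC)c2)C[C@H](OC)C=CC1O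
F4 | step 9 | (4S)-6-{(1S,2R)-1-(tert-butyldimethylsilyloxy)-1-(3,4-dimethoxyphenyl)propan-2-yl}-4-methoxycyclohex-2-en-1-one (C6 epimers) | C1([C@@H](C)[C@H](O[Si](C)(C)C(C)(C)C)c2ccc(OC)c(OC)c2)C[C@H](OC)C=CC1=O
F5 | step 6 | tert-butyl{[(1S,2R)-1-(3,4-dimethoxyphenyl)-2,3-dimethylbut-3-en-1-yl]oxy}dimethylsilane | C=C(C)[C@@H](C)[C@H](O[Si](C)(C)C(C)(C)C)c1ccc(OC)c(OC)c1
F6 | step 6 | methyl (2S,5R,6S)-6-(tert-butyldimethylsilyloxy)-6-(3,4-dimethoxyphenyl)-2-hydroxy-5-methyl-4-methylidenehexanoate | COC(=O)[C@@H](O)CC(=C)[C@@H](C)[C@H](O[Si](C)(C)C(C)(C)C)c1ccc(OC)c(OC)c1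
F7 | step 6 | methyl (2S,5R,6S)-6-(tert-butyldimethylsilyloxy)-6-(3,4-dimethoxyphenyl)-2-methoxy-5-methyl-4-methylidenehexanoate | COC(=O)[C@@H](OC)CC(=C)[C@@H](C)[C@H](O[Si](C)(C)C(C)(C)C)c1ccc(OC)c(OC)c1
F8 | step 6 | (2S,5R,6S)-6-(tert-butyldimethylsilyloxy)-6-(3,4-dimethoxyphenyl)-2-methoxy-5-methyl-4-methylidenehexanal | O=C[C@@H](OC)CC(=C)[C@@H](C)[C@H](O[Si](C)(C)C(C)(C)C)c1ccc(OC)c(OC)c1
F9 | step 8 | tertiary β-hydroxysilane from addition of Me3SiCH2 to C6 of 12 (C6 epimers) | I/C=C\[C@@H](OC)CC(O)(C[Si](C)(C)C)[C@@H](C)[C@H](O[Si](C)(C)C(C)(C)C)c1ccc(OC)c(OC)c1
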